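**Retrosynthetic overview**
- The strategy rests on the C2–C3–C4(CH3) three-carbon bridge of the cyclopentane (ring A, C1–C5). It spans the ring-fusion carbons C1 and C5, and C1 lies next to C10 of the seven-membered ring (ring B), which is taken back to a ketone.
- Ring A is disconnected at C4–C5 and C1–C2 into a methyl-substituted trimethylenemethane unit and the chiral cycloheptenone 11.
- Ring B is made first: Evans allylation sets C7, a Felkin-controlled Mukaiyama aldol sets C8, and ring-closing metathesis closes the enone.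
- After the annulation, the C10 ketone becomes the carbinol (methylenation, C8-hydroxyl-directed epoxidation, hydride opening). The exocyclic C3 methylene becomes the C3=C4 alkene (ozonolysis, thermodynamic enol triflate, reduction).
- The epoxide ring is formed last on the β face of C3=C4, followed by acylation of the C8 hydroxyl.

Key step: step 9

Remarks: Guaiane numbering is used for all bicyclic compounds. β is the face of H1 and the C10 methyl; α is the face of H5, the C7 isopropyl, the C8 oxygen and the C10 hydroxyl. Compounds 1, 2, 7, 12, 13 and 32 are taken as commercially available. The C4 configuration of the cycloadducts is written as the expected major one; it has no consequence because C4 becomes planar in step 16.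

**Route**

Step 1
Reactants: 1 (R)-4-benzyl-3-(3-methylbutanoyl)oxazolidin-2-one; 2 allyl bromide
Product: 4 (R)-4-benzyl-3-[(R)-2-isopropylpent-4-enoyl]oxazolidin-2-one, via sodium Z-enolate 3 (not isolated)
Conditions: NaHMDS, THF, −78 °C; allyl bromide, −78 to −40 °C
Reagents that add atoms: allyl bromide (2), C=CCBr
Why: Evans asymmetric alkylation: the chelated Z-enolate is allylated on the face away from the benzyl group, which sets C7 as R.

Step 2
Reactants: 4 (R)-4-benzyl-3-[(R)-2-isopropylpent-4-enoyl]oxazolidin-2-one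
Product: 5 (R)-2-isopropylpent-4-en-1-ol
Conditions: LiBH4, THF, 0 °C to rt; aqueous NaOH work-up
Reagents that add atoms: none
Why: Reductive cleavage of the imide by borohydride releases the primary alcohol without touching the stereocentre or the alkene, and the auxiliary is recovered.

Step 3
Reactants: 5 (R)-2-isopropylpent-4-en-1-ol
Product: 6 (R)-2-isopropylpent-4-enal
Conditions: Dess–Martin periodinane, CH2Cl2, 0 °C
Reagents that add atoms: none
Why: Dess–Martin oxidation under non-basic conditions should give the α-branched aldehyde without epimerisation; the volatile aldehyde is used directly in solution.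

Step 4
Reactants: 6 (R)-2-isopropylpent-4-enal; 7 2-(trimethylsilyloxy)buta-1,3-diene
Product: 9 (5R,6R)-5-hydroxy-6-isopropylnona-1,8-dien-3-one, via difluoroboryl aldolate 8 (not isolated)
Conditions: BF3·OEt2, CH2Cl2, −78 °C; cold aqueous work-up
Reagents that add atoms: 2-(trimethylsilyloxy)buta-1,3-diene (7), C=CC(=C)O[Si](C)(C)C
Why: Mukaiyama aldol addition through the terminal enol carbon of the dienol silane under Felkin–Anh control (isopropyl anti to the nucleophile, non-chelating Lewis acid) should give the 5R carbinol, the C7/C8 pair that becomes cis on ring B; the minor C5 epimer is removed by chromatography.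

Step 5
Reactants: 9 (5R,6R)-5-hydroxy-6-isopropylnona-1,8-dien-3-one
Product: 10 (5R,6R)-5-(tert-butyldimethylsilyloxy)-6-isopropylnona-1,8-dien-3-one
Conditions: TBSOTf, 2,6-lutidine, CH2Cl2, −78 °C
Reagents that add atoms: tert-butyldimethylsilyl triflate, CC(C)(C)[Si](C)(C)OS(=O)(=O)C(F)(F)F
Why: Silylation with the silyl triflate and a hindered, non-nucleophilic base at low temperature protects the alcohol before retro-aldol or oxa-Michael pathways can intervene.

Step 6
Reactants: 10 (5R,6R)-5-(tert-butyldimethylsilyloxy)-6-isopropylnona-1,8-dien-3-one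
Product: 11 (5R,6R)-6-(tert-butyldimethylsilyloxy)-5-isopropylcyclohept-2-en-1-one
Conditions: second-generation Grubbs catalyst RuCl2(=CHPh)(PCy3)(H2IMes) (3 mol%), CH2Cl2 (5 mM), 40 °C
Reagents that add atoms: none
Why: Ring-closing metathesis between the vinyl ketone and the terminal alkene closes ring B with loss of ethylene, a reliable closure for cyclohept-2-enones.

Step 7
Reactants: 12 2-bromo-3-(trimethylsilyl)prop-1-ene; 13 acetaldehyde
Product: 15 3-[(trimethylsilyl)methyl]but-3-en-2-ol (racemic), via vinyllithium 14 (not isolated)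
Conditions: tBuLi (2 equiv), Et2O, −78 °C; CH3CHO, −78 °C; H2O
Reagents that add atoms: acetaldehyde (13), CC=O
Why: Bromine–lithium exchange gives the vinyllithium, which adds to the aldehyde carbonyl; the carbinol centre is racemic and is lost on ionisation in step 9.

Step 8
Reactants: 15 3-[(trimethylsilyl)methyl]but-3-en-2-ol
Product: 16 3-acetoxy-2-[(trimethylsilyl)methyl]but-1-ene (racemic)
Conditions: Ac2O, pyridine, DMAP (cat.), CH2Cl2, 0 °C to rt
Reagents that add atoms: acetic anhydride, CC(=O)OC(C)=O
Why: Standard acetylation of the secondary allylic alcohol gives the bifunctional silyl acetate donor.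

Step 9
Reactants: 11 (5R,6R)-6-(tert-butyldimethylsilyloxy)-5-isopropylcyclohept-2-en-1-one; 16 3-acetoxy-2-[(trimethylsilyl)methyl]but-1-ene
Product: 18 trans-fused 8α-(tert-butyldimethylsilyloxy)-7α-isopropyl-4α-methyl-3-methylene-(1β-H,5α-H)-bicyclo[5.3.0]decan-10-one, via cis-fused cycloadduct 17 (not isolated)
Conditions: Pd(OAc)2 (5 mol%), P(OiPr)3 (30 mol%), 16 (1.6 equiv, slow addition), THF, reflux; then DBU (0.3 equiv), rt
Reagents that add atoms: 3-acetoxy-2-[(trimethylsilyl)methyl]but-1-ene (16), CC(OC(C)=O)C(=C)C[Si](C)(C)C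
Why: Zerovalent palladium (formed from Pd(OAc)2 and the phosphite) ionises the allylic acetate and acetate removes the silyl group, giving a zwitterionic methyl-trimethylenemethane–palladium complex that adds in Michael fashion to C5 through its methyl-bearing terminus (C4–C5 bond); this is the known palladium-catalysed trimethylenemethane (3+2) cycloaddition to cyclic enones, in which substituted donors bond through the substituted terminus. The C10 enolate then closes ring A by 5-exo attack of C1 on the C2 terminus of the π-allylpalladium unit (C1–C2 bond), which leaves the exocyclic C3 methylene and returns zerovalent palladium. C5 is set by approach to the β face, anti to the cis C7 isopropyl and C8 silyloxy groups on the α face of ring B; C4 is set in the same event (methyl expected trans to C6), and either C4 epimer serves. C1 is under thermodynamic control because it is α to the C10 ketone: DBU should convert the cis-fused kinetic adduct into the trans-fused ketone (H1 β, H5 α), expected to be the more stable epimer, and any residual cis isomer is separated and resubmitted. The step needs donor regiochemistry (intrinsic to the substituted complex), C5 facial selectivity (substrate-controlled) and conjugate addition faster than proton transfer, the last helped by excess donor added slowly.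

Step 10
Reactants: 18 trans-fused 3-methylene C10 ketone
Product: 19 8α-(tert-butyldimethylsilyloxy)-7α-isopropyl-4α-methyl-3,10-bis(methylene)-(1β-H,5α-H)-bicyclo[5.3.0]decane
Conditions: Ph3PCH3Br, KOtBu, THF, 0 °C to rt
Reagents that add atoms: methyltriphenylphosphonium bromide, C[P+](c1ccccc1)(c1ccccc1)c1ccccc1.[Br-]
Why: Wittig methylenation of the C10 ketone with the non-stabilised ylide; C1 is already at its thermodynamic configuration and the low temperature spares the β-silyloxy group.

Step 11
Reactants: 19 silyl ether diene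
Product: 20 7α-isopropyl-4α-methyl-3,10-bis(methylene)-(1β-H,5α-H)-bicyclo[5.3.0]decan-8α-ol
Conditions: TBAF, THF, rt
Reagents that add atoms: none
Why: Fluoride cleavage of the silyl ether frees the C8 hydroxyl needed as a directing group.

Step 12
Reactants: 20 homoallylic alcohol
Product: 21 spiro-epoxide at C10 (oxygen α) of alcohol 20 with the C3 methylene intact
Conditions: VO(acac)2 (5 mol%), tBuOOH (1.5 equiv, in decane), CH2Cl2, 0 °C to rt
Reagents that add atoms: tert-butyl hydroperoxide, CC(C)(C)OO
Why: Vanadium-catalysed hydroxyl-directed epoxidation: the vanadium-bound C8 alkoxide delivers oxygen to the homoallylic C10 methylene on its own α face, setting C10–O α, while the remote C3 methylene has no directing group and is left.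

Step 13
Reactants: 21 epoxy alcohol
Product: 22 7α-isopropyl-4α,10β-dimethyl-3-methylene-(1β-H,5α-H)-bicyclo[5.3.0]decane-8α,10α-diol
Conditions: LiAlH4, THF, 0 °C to rt
Reagents that add atoms: none
Why: Hydride opens the 1,1-disubstituted epoxide at its primary carbon (SN2), giving the tertiary C10 alcohol with OH α and methyl β.

Step 14
Reactants: 22 diol
Product: 23 8α,10α-bis(triethylsilyl) ether of diol 22
Conditions: TESOTf (3 equiv), 2,6-lutidine, CH2Cl2, −78 to 0 °C
Reagents that add atoms: triethylsilyl triflate, CC[Si](CC)(CC)OS(=O)(=O)C(F)(F)F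
Why: The silyl triflate silylates both the secondary and the tertiary hydroxyl, protecting them for the enolate chemistry and placing a bulky group on the α face at C10.

Step 15
Reactants: 23 bis(silyl ether)
Product: 25 8α,10α-bis(triethylsilyloxy)-7α-isopropyl-4α,10β-dimethyl-(1β-H,5α-H)-bicyclo[5.3.0]decan-3-one, via secondary ozonide 24 (not isolated)
Conditions: O3, CH2Cl2, −78 °C; PPh3, −78 °C to rt
Reagents that add atoms: ozone, [O-][O+]=O
Why: Ozonolysis of the only alkene with reductive work-up unmasks the C3 ketone.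

Step 16
Reactants: 25 C3 ketone
Product: 26 3-(trimethylsilyloxy)-3-ene (C3=C4 enol silane) of ketone 25
Conditions: Me3SiI, (Me3Si)2NH, CH2Cl2, −20 °C to rt
Reagents that add atoms: iodotrimethylsilane, C[Si](C)(C)I
Why: Enol silylation under equilibrating conditions should give the thermodynamic, more substituted C3=C4 enol silane; the C4 stereocentre is erased here.

Step 17
Reactants: 26 enol silane
Product: 28 C3 enol triflate (C3=C4) bearing the 8α,10α-bis(triethylsilyloxy) groups, via lithium enolate 27 (not isolated)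
Conditions: MeLi, THF, 0 °C; PhNTf2, −78 °C to rt
Reagents that add atoms: N-phenylbis(trifluoromethanesulfonimide), O=S(=O)(N(c1ccccc1)S(=O)(=O)C(F)(F)F)C(F)(F)F
Why: Methyllithium cleaves the enol silane to the regio-defined lithium enolate, which is O-triflated without scrambling of the double-bond position.

Step 18
Reactants: 28 enol triflate
Product: 29 8α,10α-bis(triethylsilyloxy)-7α-isopropyl-4,10β-dimethyl-(1β-H,5α-H)-bicyclo[5.3.0]dec-3-ene
Conditions: Pd(OAc)2 (5 mol%), PPh3 (10 mol%), HCO2H, Bu3N, DMF, 60 °C
Reagents that add atoms: none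
Why: Palladium-catalysed formate reduction of the enol triflate (oxidative addition, formate exchange, decarboxylation, reductive elimination) replaces the triflate by hydrogen and leaves the C3=C4 alkene in place.

Step 19
Reactants: 29 trisubstituted alkene
Product: 30 3β,4β-epoxide of alkene 29 (C4 methyl α)
Conditions: mCPBA, NaHCO3, CH2Cl2, 0 °C
Reagents that add atoms: 3-chloroperoxybenzoic acid, OOC(=O)c1cccc(Cl)c1
Why: Prilezhaev epoxidation: the trans ring fusion locks ring A as an envelope with C1 displaced to the β side, so β attack is staggered with respect to the allylic bonds at C2 and C5 (torsional steering, anti to the pseudo-axial H5), and the C10 silyloxy group on the α face rules out hydroxyl-directed delivery there.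

Step 20
Reactants: 30 epoxy bis(silyl ether)
Product: 31 3β,4β-epoxy-7α-isopropyl-4α,10β-dimethyl-(1β-H,5α-H)-bicyclo[5.3.0]decane-8α,10α-diol
Conditions: TBAF, THF, rt to 45 °C
Reagents that add atoms: none
Why: Fluoride removes both triethylsilyl ethers, and the epoxide is stable to these basic conditions.

Step 21
Reactants: 31 epoxy diol; 32 3,4-dimethoxybenzoyl chloride
Product: 33 target, the 8-O-(3,4-dimethoxybenzoyl) ester of epoxy diol 31
Conditions: Et3N, DMAP, CH2Cl2, 0 °C to rt
Reagents that add atoms: 3,4-dimethoxybenzoyl chloride (32), COc1ccc(C(Cl)=O)cc1OC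
Why: DMAP-catalysed acylation is selective for the secondary C8 hydroxyl over the tertiary C10 hydroxyl and should give the target.

**Compound list**
1 | (R)-4-benzyl-3-(3-methylbutanoyl)oxazolidin-2-one | CC(C)CC(=O)N1[C@H](Cc2ccccc2)COC1=O | starting material
2 | allyl bromide | C=CCBr | starting material
3 | sodium Z-enolate of 1 | CC(C)/C=C(\[O-])N1[C@H](Cc2ccccc2)COC1=O.[Na+] | intermediate
4 | (R)-4-benzyl-3-[(R)-2-isopropylpent-4-enoyl]oxazolidin-2-one | C=CC[C@@H](C(=O)N1[C@H](Cc2ccccc2)COC1=O)C(C)C | intermediate
5 | (R)-2-isopropylpent-4-en-1-ol | C=CC[C@@H](CO)C(C)C | intermediate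
6 | (R)-2-isopropylpent-4-enal | C=CC[C@@H](C=O)C(C)C | intermediate
7 | 2-(trimethylsilyloxy)buta-1,3-diene | C=CC(=C)O[Si](C)(C)C | starting material
8 | difluoroboryl aldolate of 9 | C=CC[C@@H]([C@H](OB(F)F)CC(=O)C=C)C(C)C | intermediate
9 | (5R,6R)-5-hydroxy-6-isopropylnona-1,8-dien-3-one | C=CC[C@@H]([C@H](O)CC(=O)C=C)C(C)C | intermediate
10 | (5R,6R)-5-(tert-butyldimethylsilyloxy)-6-isopropylnona-1,8-dien-3-one | C=CC[C@@H]([C@H](O[Si](C)(C)C(C)(C)C)CC(=O)C=C)C(C)C | intermediate
11 | (5R,6R)-6-(tert-butyldimethylsilyloxy)-5-isopropylcyclohept-2-en-1-one | CC(C)(C)[Si](C)(C)O[C@@H]1CC(=O)C=CC[C@@H]1C(C)C | intermediate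
12 | 2-bromo-3-(trimethylsilyl)prop-1-ene | C=C(Br)C[Si](C)(C)C | starting material
13 | acetaldehyde | CC=O | starting material
14 | [3-(trimethylsilyl)prop-1-en-2-yl]lithium | [Li]C(=C)C[Si](C)(C)C | intermediate
15 | 3-[(trimethylsilyl)methyl]but-3-en-2-ol (racemic) | CC(O)C(=C)C[Si](C)(C)C | intermediate
16 | 3-acetoxy-2-[(trimethylsilyl)methyl]but-1-ene (racemic) | CC(OC(C)=O)C(=C)C[Si](C)(C)C | intermediate
17 | cis-fused cycloadduct (H1 α, H5 α), C1 epimer of 18 | CC(C)(C)[Si](C)(C)O[C@@H]2CC(=O)[C@H]3CC(=C)[C@H](C)[C@H]3C[C@@H]2C(C)C | intermediate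
18 | trans-fused C10 ketone (H1 β, H5 α) with C3 exocyclic methylene, 4α-methyl, 7α-isopropyl, 8α-OTBS | CC(C)(C)[Si](C)(C)O[C@@H]2CC(=O)[C@@H]3CC(=C)[C@H](C)[C@H]3C[C@@H]2C(C)C | intermediate
19 | 3,10-bis(methylene) silyl ether | CC(C)(C)[Si](C)(C)O[C@@H]2CC(=C)[C@@H]3CC(=C)[C@H](C)[C@H]3C[C@@H]2C(C)C | intermediate
20 | 3,10-bis(methylene) 8α-alcohol | O[C@@H]2CC(=C)[C@@H]3CC(=C)[C@H](C)[C@H]3C[C@@H]2C(C)C | intermediate
21 | C10 spiro-epoxide (O α) 8α-alcohol | O[C@@H]2C[C@]4(OC4)[C@@H]3CC(=C)[C@H](C)[C@H]3C[C@@H]2C(C)C | intermediate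
22 | 8α,10α-diol (10β-methyl) with C3 methylene | O[C@@H]2C[C@](C)(O)[C@@H]3CC(=C)[C@H](C)[C@H]3C[C@@H]2C(C)C | intermediate
23 | bis(triethylsilyl) ether of 22 | CC[Si](CC)(CC)O[C@@H]2C[C@](C)(O[Si](CC)(CC)CC)[C@@H]3CC(=C)[C@H](C)[C@H]3C[C@@H]2C(C)C | intermediate
24 | secondary ozonide (spiro-1,2,4-trioxolane at C3) | CC[Si](CC)(CC)O[C@@H]2C[C@](C)(O[Si](CC)(CC)CC)[C@@H]3CC4(OCOO4)[C@H](C)[C@H]3C[C@@H]2C(C)C | intermediate
25 | C3 ketone bis(triethylsilyl) ether | CC[Si](CC)(CC)O[C@@H]2C[C@](C)(O[Si](CC)(CC)CC)[C@@H]3CC(=O)[C@H](C)[C@H]3C[C@@H]2C(C)C | intermediate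
26 | C3=C4 trimethylsilyl enol ether | CC[Si](CC)(CC)O[C@@H]2C[C@](C)(O[Si](CC)(CC)CC)[C@@H]3CC(O[Si](C)(C)C)=C(C)[C@H]3C[C@@H]2C(C)C | intermediate
27 | C3=C4 lithium enolate | CC[Si](CC)(CC)O[C@@H]2C[C@](C)(O[Si](CC)(CC)CC)[C@@H]3CC([O-])=C(C)[C@H]3C[C@@H]2C(C)C.[Li+] | intermediate
28 | C3 enol triflate (C3=C4) | CC[Si](CC)(CC)O[C@@H]2C[C@](C)(O[Si](CC)(CC)CC)[C@@H]3CC(OS(=O)(=O)C(F)(F)F)=C(C)[C@H]3C[C@@H]2C(C)C | intermediate
29 | C3=C4 alkene bis(triethylsilyl) ether | CC[Si](CC)(CC)O[C@@H]2C[C@](C)(O[Si](CC)(CC)CC)[C@@H]3CC=C(C)[C@H]3C[C@@H]2C(C)C | intermediate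
30 | 3β,4β-epoxide bis(triethylsilyl) ether | CC[Si](CC)(CC)O[C@@H]2C[C@](C)(O[Si](CC)(CC)CC)[C@@H]3C[C@H]4O[C@@]4(C)[C@H]3C[C@@H]2C(C)C | intermediate
31 | 3β,4β-epoxy-8α,10α-diol | O[C@@H]2C[C@](C)(O)[C@@H]3C[C@H]4O[C@@]4(C)[C@H]3C[C@@H]2C(C)C | intermediate
32 | 3,4-dimethoxybenzoyl chloride | COc1ccc(C(Cl)=O)cc1OC | starting material
33 | CNP0304846.1, 8-O-(3,4-dimethoxybenzoyl) ester of 31 | COc1ccc(C(=O)O[C@@H]2C[C@](C)(O)[C@@H]3C[C@H]4O[C@@]4(C)[C@H]3C[C@@H]2C(C)C)cc1OC | target

**Step count**
Total: 21 steps. Longest linear sequence: 19 steps (steps 1–6, then 9–21); steps 7–8 form the donor branch.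

**Steps most likely to fail**

Step 9. The basic trimethylenemethane–palladium intermediate may take a proton from the enolizable enone (quenching the donor or triggering loss of the C8 silyloxy group) faster than it adds. The C5 face may also be poorly differentiated, or the C1 equilibrium may not be one-sided. The fallback sets out from 11 and comes back at 18. Iodination of 11 (I2, pyridine, CH2Cl2) gives the 2-iodoenone F1. Palladium-catalysed methoxycarbonylation (PdCl2(PPh3)2, CO, MeOH, Et3N) gives the 2-methoxycarbonyl enone F2, a doubly activated and much more electrophilic acceptor. The same annulation with 16 gives the angular ester cycloadduct F3. Krapcho dealkoxycarbonylation (LiCl, wet DMSO, 130 °C) followed by the DBU equilibration returns 18.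

Step 19. Facial selectivity may be poor or reversed, with oxygen delivered to the α face of C3=C4. The fallback sets out from 29 and comes back at 30. NBS in aqueous THF should give the 3α-bromo-4β-hydroxy bromohydrin F4: the bromonium forms on the face the peracid prefers and water opens it at the tertiary C4 from the opposite face. KOtBu in THF at 0 °C closes F4 by backside displacement at C3 to the epoxide of the opposite facial sense to direct epoxidation, which is 30.

Step 4. Felkin diastereoselection may be insufficient, or the β-hydroxy enone may cyclise by oxa-Michael addition under the Lewis acid. The fallback sets out from 6 and comes back at 10. Acetate aldol of 6 with the chlorotitanium enolate of (S)-3-acetyl-4-isopropylthiazolidine-2-thione (TiCl4, iPr2NEt, CH2Cl2, −78 °C) gives the aldol adduct F5; the auxiliary (chelated enolate, attack anti to its isopropyl group) and the Felkin preference should reinforce each other. Silylation (TBSOTf, 2,6-lutidine) gives the silyl ether F6. Displacement of the auxiliary with MeNHOMe·HCl and imidazole gives the Weinreb amide F7. Vinylmagnesium bromide (THF, 0 °C, cold acidic quench) gives 10.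

**Further compounds**
F1 | step 9 | (5R,6R)-6-(tert-butyldimethylsilyloxy)-2-iodo-5-isopropylcyclohept-2-en-1-one | CC(C)(C)[Si](C)(C)O[C@@H]1CC(=O)C(I)=CC[C@@H]1C(C)C
F2 | step 9 | methyl (4R,5R)-5-(tert-butyldimethylsilyloxy)-4-isopropyl-7-oxocyclohept-1-ene-1-carboxylate | CC(C)(C)[Si](C)(C)O[C@@H]1CC(=O)C(C(=O)OC)=CC[C@@H]1C(C)C
F3 | step 9 | cis-fused cycloadduct with angular C1 methyl ester (C10 ketone, C3 methylene, 4α-methyl) | CC(C)(C)[Si](C)(C)O[C@@H]2CC(=O)[C@@]3(C(=O)OC)CC(=C)[C@H](C)[C@H]3C[C@@H]2C(C)C
F4 | step 19 | 3α-bromo-4β-hydroxy bromohydrin of 29 | CC[Si](CC)(CC)O[C@@H]2C[C@](C)(O[Si](CC)(CC)CC)[C@@H]3C[C@H](Br)[C@@](C)(O)[C@H]3C[C@@H]2C(C)C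
F5 | step 4 | (S)-3-[(3R,4R)-3-hydroxy-4-isopropylhept-6-enoyl]-4-isopropylthiazolidine-2-thione | C=CC[C@@H]([C@H](O)CC(=O)N1[C@@H](C(C)C)CSC1=S)C(C)C
F6 | step 4 | tert-butyldimethylsilyl ether of F5 | C=CC[C@@H]([C@H](O[Si](C)(C)C(C)(C)C)CC(=O)N1[C@@H](C(C)C)CSC1=S)C(C)C
F7 | step 4 | (3R,4R)-3-(tert-butyldimethylsilyloxy)-4-isopropyl-N-methoxy-N-methylhept-6-enamide | C=CC[C@@H]([C@H](O[Si](C)(C)C(C)(C)C)CC(=O)N(C)OC)C(C)C
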